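**Retrosynthetic overview**

- The hydroquinone is unmasked last (CAN, then dithionite) from a trimethyl ether. Its (E)-chloroalkene comes from chloride capture of an α-aryl vinyl cation (from an enol triflate), and the enol triflate from reductive enolate formation on an aryl enone made by carbonylative Stille coupling of a bicyclic enol triflate with an aryl stannane.
- The bicyclic enol triflate comes from a trans-decalin enone carrying a phenylsulfonyl group; Li/NH3 removes this activating group and forms the enolate in the same pot.
- Key disconnection: the bond between the gem-dimethyl carbon and the neighbouring CH2 of the gem-dimethylcyclohexane ring (ring A). Hydrogen-atom transfer to an isopropenyl group gives the tertiary radical, which closes 6-endo onto a 2-(phenylsulfonyl)allyl arm.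
- Enabling feature: in ring A the quaternary C(CH3)2 carbon is bonded to the ring-fusion CH, and the other fusion atom is a quaternary C-CH3 next to the sp2 carbon of ring B. This is the isopropenyl-bearing CH and the α'-carbon of (R)-carvone, so ring B, its methyl and the fusion CH are bought, and the fusion quaternary centre is set by two enolate alkylations before ring A closes.
- Ring order: the arene (bought) and ring B (carvone) come first; ring A is closed last, in step 5.

Key step: step 5

Remark on the chemistry: ring A is the gem-dimethylcyclohexane and ring B the methyl-bearing ring that carries the chloroalkylidene group; (R)-(-)-carvone, phenyl vinyl sulfone and 5-bromovanillin are taken as the commercial starting materials, and the allylic bromide and the aryl stannane are made in the route.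

**Step 1**
Reactants: 1 phenyl vinyl sulfone
Product: 2 2-(phenylsulfonyl)prop-2-en-1-ol
Conditions: aq. HCHO (37%), DABCO (0.5 equiv), THF, rt
Reagents that add atoms: formaldehyde, C=O
Why: Morita-Baylis-Hillman hydroxymethylation, in which the DABCO adduct of the vinyl sulfone adds to formaldehyde and DABCO is eliminated again.

**Step 2**
Reactants: 2 2-(phenylsulfonyl)prop-2-en-1-ol
Product: 3 3-bromo-2-(phenylsulfonyl)prop-1-ene
Conditions: PBr3 (0.4 equiv), Et2O, 0 °C
Reagents that add atoms: phosphorus tribromide, BrP(Br)Br
Why: Conversion of a primary allylic alcohol into the bromide through its phosphite ester (SN2) should proceed without touching the vinyl sulfone.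

**Step 3**
Reactants: 4 (R)-(-)-carvone
Product: 6 (5R,6S)-2,6-dimethyl-5-(prop-1-en-2-yl)cyclohex-2-en-1-one (trans-6-methylcarvone; its 6-epimer is carried along), via lithium dienolate of carvone 5 (not isolated)
Conditions: LDA, THF, -78 °C; MeI, -78 → 0 °C
Reagents that add atoms: iodomethane, CI
Why: Kinetic α'-deprotonation gives the cross-conjugated dienolate, which is C-methylated (enolate alkylation); the new centre is flattened again in step 4, so its configuration does not matter.

**Step 4**
Reactants: 6 trans-6-methylcarvone, 3 3-bromo-2-(phenylsulfonyl)prop-1-ene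
Product: 8 (5S,6S)-2,6-dimethyl-6-[2-(phenylsulfonyl)prop-2-en-1-yl]-5-(prop-1-en-2-yl)cyclohex-2-en-1-one, via lithium dienolate of 6-methylcarvone 7 (not isolated)
Conditions: LDA, THF, -78 → -30 °C; then 3, -78 °C → rt
Reagents that add atoms: none
Why: Enolate C-alkylation with the activated allylic bromide (SN2 or SN2', same product) builds the quaternary centre; the electrophile should enter anti to the neighbouring isopropenyl group, as in alkylations of 6-alkylcarvones, so the sulfonylallyl arm ends trans and the methyl cis to isopropenyl.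

**Step 5**
Reactants: 8 (5S,6S)-2,6-dimethyl-6-[2-(phenylsulfonyl)prop-2-en-1-yl]-5-(prop-1-en-2-yl)cyclohex-2-en-1-one
Product: 9 (4aS,8aS)-2,5,5,8a-tetramethyl-7-(phenylsulfonyl)-4a,5,6,7,8,8a-hexahydronaphthalen-1(4H)-one (both epimers at C-7)
Conditions: Fe(acac)3 (30 mol %), PhSiH3 (2.5 equiv), EtOH/(CH2OH)2 5:1, 0.01 M, 60 °C
Reagents that add atoms: none
Why: An iron hydride formed from Fe(acac)3 and PhSiH3 transfers a hydrogen atom to the CH2 terminus of the isopropenyl group, which creates one methyl of the gem-dimethyl pair and a nucleophilic tertiary radical next to the ring-fusion CH; this radical adds to the unsubstituted terminus of the 2-sulfonylallyl arm, and the α-sulfonyl radical is then reduced and protonated. The closest known reaction type is the Fe(acac)3/PhSiH3 reductive olefin coupling (MHAT-initiated Giese addition) in its intramolecular form. Ring A closes in the 6-endo-trig mode, preferred over 5-exo because the polarity-matched position is the CH2 terminus and the alternative would join two fully substituted carbons. The new quaternary carbon bears two identical methyls and is not stereogenic; the ring-fusion centres are already present (CH from carvone, C-CH3 from step 4) and their trans arms can only close to the trans-decalin; the one new stereocentre (C-SO2Ph) is uncontrolled and is erased in step 6. The step needs hydrogen-atom transfer to the electron-rich 1,1-disubstituted alkene in the presence of the ring enone and the vinyl sulfone, which their electron-poor character should secure, and it needs cyclisation to outrun reduction of the radical or intermolecular addition, which the fast intramolecular addition to a vinyl sulfone at high dilution should secure.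

**Step 6**
Reactants: 9 (4aS,8aS)-2,5,5,8a-tetramethyl-7-(phenylsulfonyl)-4a,5,6,7,8,8a-hexahydronaphthalen-1(4H)-one
Product: 11 (4aS,8aS)-2,5,5,8a-tetramethyl-3,4,4a,5,6,7,8,8a-octahydronaphthalen-1-yl trifluoromethanesulfonate, via desulfonylated lithium enolate 10 (not isolated)
Conditions: Li (4.2 equiv), NH3(l)/THF, -78 °C, substrate added to the metal solution; NH3 off; PhNTf2, THF, 0 °C → rt
Reagents that add atoms: N-phenylbis(trifluoromethanesulfonimide), FC(F)(F)S(=O)(=O)N(c1ccccc1)S(=O)(=O)C(F)(F)F
Why: Dissolving-metal reduction converts the enone into the regiodefined tetrasubstituted lithium enolate and cleaves the alkyl phenyl sulfone in the same operation (reductive desulfonylation), and O-triflation of the enolate follows the enone reduction-enolate triflation protocol; no stereocentre is formed.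

**Step 7**
Reactants: 12 5-bromovanillin
Product: 14 2-bromo-6-methoxybenzene-1,4-diol, via 3-bromo-4-hydroxy-5-methoxyphenyl formate 13 (not isolated)
Conditions: H2O2 (30% aq.), NaOH, H2O/THF, 0 °C → rt, under N2
Reagents that add atoms: hydrogen peroxide, OO
Why: Dakin oxidation of a para-hydroxybenzaldehyde (aryl migration in the peroxide adduct, then hydrolysis of the aryl formate) should give the hydroquinone with bromine next to the hydroxyl that is flanked by methoxy.

**Step 8**
Reactants: 14 2-bromo-6-methoxybenzene-1,4-diol
Product: 15 1-bromo-2,3,5-trimethoxybenzene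
Conditions: MeI, K2CO3, acetone, reflux, under N2
Reagents that add atoms: iodomethane, CI
Why: Williamson O-methylation; methyl ethers are chosen because they should survive Li/NH3, cannot trap the vinyl cation of step 12 through a neighbouring oxygen, and the para pair can be removed oxidatively at the end.

**Step 9**
Reactants: 15 1-bromo-2,3,5-trimethoxybenzene
Product: 17 trimethyl(2,3,5-trimethoxyphenyl)stannane, via 2,3,5-trimethoxyphenyllithium 16 (not isolated)
Conditions: n-BuLi, THF, -78 °C; Me3SnCl, -78 °C → rt
Reagents that add atoms: chlorotrimethylstannane, C[Sn](C)(C)Cl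
Why: Bromine-lithium exchange fixes the metal at the required ring position, and the aryllithium is stannylated.

**Step 10**
Reactants: 11 bicyclic enol triflate, 17 trimethyl(2,3,5-trimethoxyphenyl)stannane
Product: 18 [(4aS,8aS)-2,5,5,8a-tetramethyl-3,4,4a,5,6,7,8,8a-octahydronaphthalen-1-yl](2,3,5-trimethoxyphenyl)methanone
Conditions: Pd(PPh3)4 (5 mol %), LiCl (3 equiv), CO (1-3 atm), 1,4-dioxane, 90 °C
Reagents that add atoms: carbon monoxide, [C-]#[O+]
Why: Carbonylative Stille coupling (oxidative addition into the enol triflate, CO insertion, aryl transfer from tin, reductive elimination) should attach the chlorine-bearing carbon of the target as an aryl ketone at the hindered ring carbon.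

**Step 11**
Reactants: 18 aryl enone
Product: 20 (2,3,5-trimethoxyphenyl)[(2S,4aS,8aS)-2,5,5,8a-tetramethyloctahydronaphthalen-1(2H)-ylidene]methyl trifluoromethanesulfonate (E/Z mixture), via lithium enolate of the reduced ketone 19 (not isolated)
Conditions: Li (2.2 equiv), NH3(l)/THF, -78 °C; NH3 off; PhNTf2, THF, -78 → 0 °C
Reagents that add atoms: N-phenylbis(trifluoromethanesulfonimide), FC(F)(F)S(=O)(=O)N(c1ccccc1)S(=O)(=O)C(F)(F)F
Why: Dissolving-metal reduction of the enone gives the regiodefined enolate, trapped on oxygen (reductive enolate generation and triflation); the CH(CH3) stereocentre is set by protonation of the β-carbanion from the face opposite the axial angular methyl, which places the new methyl axial and free of allylic 1,3-strain with the exocyclic enolate, and the enolate geometry is left open because step 12 is stereoconvergent.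

**Step 12**
Reactants: 20 enol triflate (E/Z mixture)
Product: 21 1-{(E)-chloro[(2S,4aS,8aS)-2,5,5,8a-tetramethyloctahydronaphthalen-1(2H)-ylidene]methyl}-2,3,5-trimethoxybenzene
Conditions: n-Bu4NCl (5 equiv), 2,6-lutidine (0.2 equiv), HFIP/CH2Cl2 4:1, 0.02 M, 45 °C
Reagents that add atoms: tetrabutylammonium chloride, [Cl-].CCCC[N+](CCCC)(CCCC)CCCC
Why: Vinylic SN1 substitution, in which both triflate isomers ionise to the same linear aryl-stabilised vinyl cation and chloride enters in the alkene plane from the side of the CH(CH3) carbon (in-plane substituent H) and not from the side of the quaternary carbon (in-plane substituent a ring CH2), which should give the chloride with Cl cis to CH(CH3) and the arene cis to the quaternary carbon.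

**Step 13**
Reactants: 21 (E)-vinyl chloride trimethyl ether
Product: 22 2-{(E)-chloro[(2S,4aS,8aS)-2,5,5,8a-tetramethyloctahydronaphthalen-1(2H)-ylidene]methyl}-6-methoxycyclohexa-2,5-diene-1,4-dione
Conditions: CAN (2.5 equiv), MeCN/H2O 3:1, 0 °C
Reagents that add atoms: water, O
Why: Oxidative demethylation of the para-dimethoxy pair of a 1,2,4-trioxygenated arene by CAN should give the 2-methoxy-1,4-benzoquinone, with the third methoxy kept as the vinylogous ester and the hindered chloroalkene untouched.

**Step 14**
Reactants: 22 methoxyquinone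
Product: 23 2-{(E)-chloro[(2S,4aS,8aS)-2,5,5,8a-tetramethyloctahydronaphthalen-1(2H)-ylidene]methyl}-6-methoxybenzene-1,4-diol (target, CNP0162917.1)
Conditions: Na2S2O4 (aq., excess), THF/H2O, rt, under Ar
Reagents that add atoms: none
Why: Dithionite reduction of the quinone to the hydroquinone leaves the vinyl chloride and the stereocentres untouched.

**Compound list**

1 | phenyl vinyl sulfone | C=CS(=O)(=O)c1ccccc1 | starting material
2 | 2-(phenylsulfonyl)prop-2-en-1-ol | C=C(CO)S(=O)(=O)c1ccccc1 | intermediate
3 | 3-bromo-2-(phenylsulfonyl)prop-1-ene | C=C(CBr)S(=O)(=O)c1ccccc1 | intermediate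
4 | (R)-(-)-carvone | O=C1C(C)=CC[C@@H](C(C)=C)C1 | starting material
5 | lithium dienolate of carvone (α'-deprotonated, O-lithiated) | [Li]OC1=C[C@H](C(C)=C)CC=C1C | intermediate
6 | (5R,6S)-2,6-dimethyl-5-(prop-1-en-2-yl)cyclohex-2-en-1-one (trans-6-methylcarvone, major epimer) | O=C1C(C)=CC[C@@H](C(C)=C)[C@@H]1C | intermediate
7 | lithium dienolate of 6-methylcarvone (O-lithiated) | [Li]OC1=C(C)[C@H](C(C)=C)CC=C1C | intermediate
8 | (5S,6S)-2,6-dimethyl-6-[2-(phenylsulfonyl)prop-2-en-1-yl]-5-(prop-1-en-2-yl)cyclohex-2-en-1-one | O=C1C(C)=CC[C@@H](C(C)=C)[C@]1(C)CC(=C)S(=O)(=O)c2ccccc2 | intermediate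
9 | (4aS,8aS)-2,5,5,8a-tetramethyl-7-(phenylsulfonyl)-4a,5,6,7,8,8a-hexahydronaphthalen-1(4H)-one (C-7 epimers) | O=C1C(C)=CC[C@H]2C(C)(C)CC(S(=O)(=O)c3ccccc3)C[C@]12C | intermediate
10 | lithium (4aS,8aS)-2,5,5,8a-tetramethyl-3,4,4a,5,6,7,8,8a-octahydronaphthalen-1-olate | [Li]OC1=C(C)CC[C@H]2C(C)(C)CCC[C@]12C | intermediate
11 | (4aS,8aS)-2,5,5,8a-tetramethyl-3,4,4a,5,6,7,8,8a-octahydronaphthalen-1-yl trifluoromethanesulfonate | O=S(=O)(OC1=C(C)CC[C@H]2C(C)(C)CCC[C@]12C)C(F)(F)F | intermediate
12 | 5-bromovanillin (3-bromo-4-hydroxy-5-methoxybenzaldehyde) | COc1cc(C=O)cc(Br)c1O | starting material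
13 | 3-bromo-4-hydroxy-5-methoxyphenyl formate | COc1cc(OC=O)cc(Br)c1O | intermediate
14 | 2-bromo-6-methoxybenzene-1,4-diol | COc1cc(O)cc(Br)c1O | intermediate
15 | 1-bromo-2,3,5-trimethoxybenzene | COc1cc(OC)cc(Br)c1OC | intermediate
16 | 2,3,5-trimethoxyphenyllithium | [Li]c1cc(OC)cc(OC)c1OC | intermediate
17 | trimethyl(2,3,5-trimethoxyphenyl)stannane | COc1cc(OC)c(OC)c([Sn](C)(C)C)c1 | intermediate
18 | [(4aS,8aS)-2,5,5,8a-tetramethyl-3,4,4a,5,6,7,8,8a-octahydronaphthalen-1-yl](2,3,5-trimethoxyphenyl)methanone | COc1cc(C(=O)C2=C(C)CC[C@H]3C(C)(C)CCC[C@]23C)c(OC)c(OC)c1 | intermediate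
19 | lithium (2,3,5-trimethoxyphenyl)[(2S,4aS,8aS)-2,5,5,8a-tetramethyloctahydronaphthalen-1(2H)-ylidene]methanolate (E/Z mixture) | COc1cc(C(O[Li])=C2[C@@H](C)CC[C@H]3C(C)(C)CCC[C@]23C)c(OC)c(OC)c1 | intermediate
20 | (2,3,5-trimethoxyphenyl)[(2S,4aS,8aS)-2,5,5,8a-tetramethyloctahydronaphthalen-1(2H)-ylidene]methyl trifluoromethanesulfonate (E/Z mixture) | COc1cc(C(OS(=O)(=O)C(F)(F)F)=C2[C@@H](C)CC[C@H]3C(C)(C)CCC[C@]23C)c(OC)c(OC)c1 | intermediate
21 | 1-{(E)-chloro[(2S,4aS,8aS)-2,5,5,8a-tetramethyloctahydronaphthalen-1(2H)-ylidene]methyl}-2,3,5-trimethoxybenzene | COc1cc(/C(Cl)=C2/[C@@H](C)CC[C@H]3C(C)(C)CCC[C@]23C)c(OC)c(OC)c1 | intermediate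
22 | 2-{(E)-chloro[(2S,4aS,8aS)-2,5,5,8a-tetramethyloctahydronaphthalen-1(2H)-ylidene]methyl}-6-methoxycyclohexa-2,5-diene-1,4-dione | COC1=CC(=O)C=C(/C(Cl)=C2/[C@@H](C)CC[C@H]3C(C)(C)CCC[C@]23C)C1=O | intermediate
23 | 2-{(E)-chloro[(2S,4aS,8aS)-2,5,5,8a-tetramethyloctahydronaphthalen-1(2H)-ylidene]methyl}-6-methoxybenzene-1,4-diol | COc1cc(O)cc(/C(Cl)=C2/[C@@H](C)CC[C@H]3C(C)(C)CCC[C@]23C)c1O | target

**Step count and risks**

Total step count: 14. Longest linear sequence: 10 steps (steps 1, 2, 4, 5, 6, 10, 11, 12, 13, 14); 9 steps from (R)-carvone.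

Steps most likely to fail:

Step 12. Ionisation of the enol triflate may be slow, the vinyl cation may be captured by the solvent or by the arene of a second molecule, or chloride may enter without enough preference for the less hindered side. The fallback sets out from 20: nickel-catalysed triflate-to-chloride exchange (Ni(cod)2 cat., LiCl, DMA/THF, rt) should retain the enol triflate geometry and give 21 together with its geometric isomer 1-{(Z)-chloro[(2S,4aS,8aS)-2,5,5,8a-tetramethyloctahydronaphthalen-1(2H)-ylidene]methyl}-2,3,5-trimethoxybenzene F1. F1 is equilibrated with 21 by reversible C-protonation (cat. HCl, HFIP), 21 is separated and F1 is recycled; the route is rejoined at 21.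

Step 11. Because the enone is twisted, electron transfer may stop at the aryl ketyl and lead to 1,2-reduction or pinacol coupling, an ortho methoxy group may be lost, or protonation at the methyl-bearing carbon may occur from both faces. The fallback sets out from 18: carbonyl-directed hydrogenation with Crabtree's catalyst ([Ir(cod)(PCy3)(py)]PF6, H2, CH2Cl2) should deliver both hydrogens from the face opposite the angular methyl and give the saturated ketone [(1S,2S,4aS,8aS)-2,5,5,8a-tetramethyldecahydronaphthalen-1-yl](2,3,5-trimethoxyphenyl)methanone F2. Deprotonation of F2 with KHMDS and O-triflation with PhNTf2 (THF, -78 °C) then gives 20, where the route is rejoined.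

Step 10. Aryl transfer from the ortho-substituted stannane to the hindered acyl-palladium may be slow, so that direct coupling without CO or reduction of the triflate competes. The fallback sets out from 11: palladium-catalysed aminocarbonylation (Pd(OAc)2, Xantphos, CO, MeNHOMe·HCl, Et3N, toluene, 80 °C) gives the Weinreb amide (4aS,8aS)-N-methoxy-N,2,5,5,8a-pentamethyl-3,4,4a,5,6,7,8,8a-octahydronaphthalene-1-carboxamide F3. Addition of aryllithium 16 (made again from 15 with n-BuLi, THF, -78 °C) to F3 gives 18, where the route is rejoined.

**Further compounds**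

F1 | step 12 | 1-{(Z)-chloro[(2S,4aS,8aS)-2,5,5,8a-tetramethyloctahydronaphthalen-1(2H)-ylidene]methyl}-2,3,5-trimethoxybenzene | COc1cc(/C(Cl)=C2\[C@@H](C)CC[C@H]3C(C)(C)CCC[C@]23C)c(OC)c(OC)c1
F2 | step 11 | [(1S,2S,4aS,8aS)-2,5,5,8a-tetramethyldecahydronaphthalen-1-yl](2,3,5-trimethoxyphenyl)methanone | COc1cc(C(=O)[C@H]2[C@@H](C)CC[C@H]3C(C)(C)CCC[C@]23C)c(OC)c(OC)c1
F3 | step 10 | (4aS,8aS)-N-methoxy-N,2,5,5,8a-pentamethyl-3,4,4a,5,6,7,8,8a-octahydronaphthalene-1-carboxamide | CON(C)C(=O)C1=C(C)CC[C@H]2C(C)(C)CCC[C@]12C
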